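**Assumption:** the target, 2,4,7-tribromo-3-chloro-1H-indole, has no stereocentre, so no enantiocontrol is needed; 3,6-dibromo-2-fluorobenzaldehyde is taken as a catalogue compound.

## Retrosynthetic overview

1. Target 15 ⇐ N-tosyl indole 14 by N-desulfonylation (last step).
2. 14 ⇐ bromoalkyne sulfonanilide 12: ring B (pyrrole) is closed by a chloro-aminocyclization that forms N1–C2 and C3–Cl together, with C2–Br carried in on the alkyne (proposed new step).
3. 12 ⇐ 10 ⇐ 8: C(sp)–H bromination and N-tosylation of 3,6-dibromo-2-ethynylaniline.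
4. 8 ⇐ 5 ⇐ 3 ⇐ 1: azide reduction, one-carbon aldehyde-to-alkyne homologation, and SNAr of fluoride by azide.
5. Ring order: ring A (benzene, both aryl bromides in place) is bought; ring B is the only ring formed (step 6).

## Route

Step 1
Reactants: 1 3,6-dibromo-2-fluorobenzaldehyde; 2 sodium azide
Product: 3 2-azido-3,6-dibromobenzaldehyde
Conditions: NaN3 (1.3 equiv), DMSO, 45 °C, dark
Reagents that add atoms: sodium azide, [N-]=[N+]=[N-].[Na+]
Why: Nucleophilic aromatic substitution (addition–elimination); the fluoride ortho to the formyl group is displaced far faster than either bromide, and the mild temperature keeps the ortho-azido aldehyde intact.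

Step 2
Reactants: 3 2-azido-3,6-dibromobenzaldehyde; 4 dimethyl (1-diazo-2-oxopropyl)phosphonate (Ohira–Bestmann reagent)
Product: 5 2-azido-1,4-dibromo-3-ethynylbenzene
Conditions: K2CO3 (2 equiv), MeOH, 0 °C to rt, dark
Reagents that add atoms: dimethyl (1-diazo-2-oxopropyl)phosphonate, CC(=O)C(=[N+]=[N-])P(=O)(OC)OC
Why: Ohira–Bestmann variant of the Seyferth–Gilbert homologation; the diazomethylphosphonate anion released by methanolysis turns the electron-poor aldehyde into the terminal alkyne at room temperature, and aryl azide and aryl bromides tolerate K2CO3/MeOH.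

Step 3
Reactants: 5 2-azido-1,4-dibromo-3-ethynylbenzene; 6 triphenylphosphine
Product: 8 3,6-dibromo-2-ethynylaniline, via iminophosphorane 7 (not isolated)
Conditions: PPh3 (1.1 equiv), THF, rt; then H2O, 60 °C
Reagents that add atoms: none
Why: Staudinger reduction; the phosphine attacks only the azide (N2 loss), and hydrolysis of the iminophosphorane gives the aniline without touching the C–Br bonds or the alkyne.

Step 4
Reactants: 8 3,6-dibromo-2-ethynylaniline; 9 4-methylbenzenesulfonyl chloride
Product: 10 N-(3,6-dibromo-2-ethynylphenyl)-4-methylbenzenesulfonamide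
Conditions: TsCl (1.5 equiv), pyridine, 60 °C
Reagents that add atoms: 4-methylbenzenesulfonyl chloride, Cc1ccc(cc1)S(=O)(=O)Cl
Why: N-sulfonylation of an aniline; warm pyridine drives the hindered, weakly basic amine to the mono-sulfonamide, which deactivates the arene and provides the acidic N–H needed in step 6.

Step 5
Reactants: 10 N-(3,6-dibromo-2-ethynylphenyl)-4-methylbenzenesulfonamide; 11 N-bromosuccinimide
Product: 12 N-[3,6-dibromo-2-(bromoethynyl)phenyl]-4-methylbenzenesulfonamide
Conditions: NBS (1.15 equiv), AgNO3 (5 mol %), acetone, rt, 1 h, dark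
Reagents that add atoms: N-bromosuccinimide, O=C1CCC(=O)N1Br
Why: AgNO3-catalysed electrophilic bromination of a terminal alkyne C–H through the ArC≡CAg acetylide; the neutral, fast conditions leave the sulfonamide N–H and the deactivated arene alone.

Step 6
Reactants: 12 N-[3,6-dibromo-2-(bromoethynyl)phenyl]-4-methylbenzenesulfonamide; 13 N-chlorosuccinimide
Product: 14 2,4,7-tribromo-3-chloro-1-(4-methylbenzenesulfonyl)-1H-indole
Conditions: NCS (1.2 equiv), Ph3P=S (10 mol %), CH2Cl2, 0 °C to rt, dark
Reagents that add atoms: N-chlorosuccinimide, O=C1CCC(=O)N1Cl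
Why: Proposed new method: Lewis-base-catalysed 5-endo-dig chloro-aminocyclization onto a 1-bromoalkyne. Ph3P=S takes Cl+ from NCS to give [Ph3P–S–Cl]+ succinimidate; the succinimidate hydrogen-bonds to and deprotonates the acidic sulfonanilide N–H; the nitrogen then attacks the bromine-bearing alkyne carbon anti to chlorenium delivery at the aryl-bearing carbon in a concerted, nucleophile-assisted addition. The ortho tether allows only this regiochemistry, so Br stays on C2 and Cl enters at C3, with aromatisation as driving force. The closest known reactions are electrophilic halocyclizations of 2-alkynyl sulfonanilides to 3-haloindoles (I2, ICl, CuCl2) and phosphine-sulfide-catalysed NCS chlorinations, neither shown on a haloalkyne.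

Step 7
Reactants: 14 2,4,7-tribromo-3-chloro-1-(4-methylbenzenesulfonyl)-1H-indole
Product: 15 2,4,7-tribromo-3-chloro-1H-indole
Conditions: Cs2CO3 (3 equiv), THF/MeOH 2:1, rt
Reagents that add atoms: none
Why: Base-mediated methanolysis of an N-sulfonyl indole (N-desulfonylation); methoxide attacks sulfur, the electron-poor tetrahaloindolide is a good leaving group, and the C–Br and C–Cl bonds are untouched at room temperature.

## Compound list

1 | 3,6-dibromo-2-fluorobenzaldehyde | O=Cc1c(F)c(Br)ccc1Br | starting material
2 | sodium azide | [N-]=[N+]=[N-].[Na+] | starting material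
3 | 2-azido-3,6-dibromobenzaldehyde | O=Cc1c(N=[N+]=[N-])c(Br)ccc1Br | intermediate
4 | dimethyl (1-diazo-2-oxopropyl)phosphonate | CC(=O)C(=[N+]=[N-])P(=O)(OC)OC | starting material
5 | 2-azido-1,4-dibromo-3-ethynylbenzene | C#Cc1c(N=[N+]=[N-])c(Br)ccc1Br | intermediate
6 | triphenylphosphine | c1ccc(cc1)P(c1ccccc1)c1ccccc1 | starting material
7 | N-(3,6-dibromo-2-ethynylphenyl)iminotriphenylphosphorane | C#Cc1c(N=P(c2ccccc2)(c2ccccc2)c2ccccc2)c(Br)ccc1Br | intermediate
8 | 3,6-dibromo-2-ethynylaniline | C#Cc1c(N)c(Br)ccc1Br | intermediate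
9 | 4-methylbenzenesulfonyl chloride | Cc1ccc(cc1)S(=O)(=O)Cl | starting material
10 | N-(3,6-dibromo-2-ethynylphenyl)-4-methylbenzenesulfonamide | C#Cc1c(NS(=O)(=O)c2ccc(C)cc2)c(Br)ccc1Br | intermediate
11 | N-bromosuccinimide | O=C1CCC(=O)N1Br | starting material
12 | N-[3,6-dibromo-2-(bromoethynyl)phenyl]-4-methylbenzenesulfonamide | BrC#Cc1c(NS(=O)(=O)c2ccc(C)cc2)c(Br)ccc1Br | intermediate
13 | N-chlorosuccinimide | O=C1CCC(=O)N1Cl | starting material
14 | 2,4,7-tribromo-3-chloro-1-(4-methylbenzenesulfonyl)-1H-indole | Cc1ccc(cc1)S(=O)(=O)n1c(Br)c(Cl)c2c(Br)ccc(Br)c12 | intermediate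
15 | 2,4,7-tribromo-3-chloro-1H-indole | Clc1c(Br)[nH]c2c(Br)ccc(Br)c12 | target

## Summary

Total step count: 7. Longest linear sequence: 7 steps (fully linear from 1).

Three steps most likely to fail:

**Step 6 (proposed new step).** Cl+ may instead attack the bromine-bearing carbon and exchange halogen, giving the 3-bromo-2-chloro isomer or dihalo mixtures. The alkyne may also be dichlorinated, or the substrate may rest as the N-chlorosulfonamide and chlorinate the ring para to nitrogen. The fallback uses known chemistry, sets out from 12 and comes back at 15. Compound 12 is cyclised without chlorine by carbonate-promoted 5-endo-dig hydroamination of the o-(bromoethynyl)sulfonanilide (K2CO3, DMF, 60 °C) to 2,4,7-tribromo-1-(4-methylbenzenesulfonyl)-1H-indole F1. Cs2CO3 in THF/MeOH at rt then removes the tosyl group to give 2,4,7-tribromo-1H-indole F2, which is used at once. NCS (13) in DMF at 0 °C chlorinates C3, the only activated open position, by ordinary electrophilic 3-halogenation of an indole, giving 15.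

**Step 4.** The amine is flanked by bromine and the ethynyl group and is weakly nucleophilic, so sulfonylation may stall or give the bis-sulfonimide. The fallback sets out from 1 and comes back at 10, bringing the nitrogen in already sulfonylated. Compound 1 is heated with 4-methylbenzenesulfonamide and K2CO3 in DMSO at 90 °C (SNAr of the sulfonamidate at C–F) to give N-(3,6-dibromo-2-formylphenyl)-4-methylbenzenesulfonamide F3. Ohira–Bestmann homologation of F3 with 4 (K2CO3, MeOH, rt) gives 10, so no azide and no sulfonylation of a hindered aniline are needed.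

**Step 2.** The aldehyde is hindered on both sides, and the ortho azide may react with the diazophosphonate anion or degrade under base. The fallback sets out from 3 and comes back at 8, removing the azide before the homologation. Compound 3 is treated with PPh3 (6) in THF to give 3,6-dibromo-2-[(triphenyl-λ5-phosphanylidene)amino]benzaldehyde F4, which is not isolated. Hydrolysis in aqueous THF with a little AcOH at 50 °C gives 2-amino-3,6-dibromobenzaldehyde F5. Ohira–Bestmann homologation of F5 with 4 (K2CO3, MeOH, rt) gives 8.

## Further compounds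

F1 | step 6 | 2,4,7-tribromo-1-(4-methylbenzenesulfonyl)-1H-indole | Cc1ccc(cc1)S(=O)(=O)n1c(Br)cc2c(Br)ccc(Br)c12
F2 | step 6 | 2,4,7-tribromo-1H-indole | Brc1cc2c(Br)ccc(Br)c2[nH]1
F3 | step 4 | N-(3,6-dibromo-2-formylphenyl)-4-methylbenzenesulfonamide | O=Cc1c(NS(=O)(=O)c2ccc(C)cc2)c(Br)ccc1Br
F4 | step 2 | 3,6-dibromo-2-[(triphenyl-λ5-phosphanylidene)amino]benzaldehyde | O=Cc1c(N=P(c2ccccc2)(c2ccccc2)c2ccccc2)c(Br)ccc1Br
F5 | step 2 | 2-amino-3,6-dibromobenzaldehyde | O=Cc1c(N)c(Br)ccc1Br
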